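**Plan**

- Retrosynthesis: the free phenol and the acetyl group are unmasked last (TIPS ether, dioxolane). The C9 carbinol is traced back to an E-propenyl group (C=C cleavage). The C7–C8 bond is then cut by a retro-[2,3]-Wittig shift to a benzyl allyl ether, which is cut at its benzylic C–O bond and at its enol ether C–O bond.
- Enabling feature: C7 (benzylic carbinol on ring A, the 4-hydroxy-3-methoxyphenyl ring) and C8 (carrying the ring B aryloxy group) are neighbouring oxygen-bearing carbons. C7 can therefore serve as a benzylic α-oxy carbanion and C8 as the oxygen-bearing end of an aryl enol ether, with C9 held as a propenyl carbon.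
- Forward: ring B phenol (ketone as ketal) plus but-3-yn-2-one gives the E-aryloxy enone, then the R allylic alcohol. Ring A arrives as O-TIPS vanillyl bromide from vanillin. A Williamson ether joins the halves and the [2,3]-Wittig shift forms C7–C8. Both rings are bought; none is closed.
- Finish: alkene cleavage with reduction gives the C9 CH2OH, then ketal and silyl ether are removed.
- Stereochemistry: one reagent-controlled centre (R carbinol, CBS reduction). The rearrangement relays it to C8 (S). The E enol ether with ring A exo sets C7 (R), i.e. erythro.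

Key step: step 8

Remark: C7, C8 and C9 denote the benzylic carbinol carbon, the aryloxy-bearing carbon and the CH2OH carbon; the SMILES string encodes the (7R,8S) erythro isomer, and this is the isomer made.

**Route**

Step 1
Reactants: 1 acetosyringone [1-(4-hydroxy-3,5-dimethoxyphenyl)ethan-1-one]
Product: 2 2,6-dimethoxy-4-(2-methyl-1,3-dioxolan-2-yl)phenol
Conditions: HOCH2CH2OH (5 equiv), p-TsOH·H2O (2 mol%), toluene, reflux, Dean–Stark; Et3N quench
Reagents that add atoms: ethylene glycol, OCCO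
Why: Acid-catalysed ketalisation with azeotropic removal of water should mask the aryl ketone against n-BuLi and NaBH4 while leaving the phenol free for the next step.

Step 2
Reactants: 2 2,6-dimethoxy-4-(2-methyl-1,3-dioxolan-2-yl)phenol; 3 but-3-yn-2-one
Product: 4 (E)-4-[2,6-dimethoxy-4-(2-methyl-1,3-dioxolan-2-yl)phenoxy]but-3-en-2-one
Conditions: DABCO (1,4-diazabicyclo[2.2.2]octane, 10 mol%), CH2Cl2, 0 °C → rt
Reagents that add atoms: none
Why: Amine-catalysed oxa-Michael addition of a phenol to an ynone proceeds through a β-ammonium enone by addition–elimination and should deliver the thermodynamically preferred E β-aryloxy enone.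

Step 3
Reactants: 4 (E)-4-[2,6-dimethoxy-4-(2-methyl-1,3-dioxolan-2-yl)phenoxy]but-3-en-2-one
Product: 5 (R,E)-4-[2,6-dimethoxy-4-(2-methyl-1,3-dioxolan-2-yl)phenoxy]but-3-en-2-ol
Conditions: (S)-2-methyl-CBS-oxazaborolidine [(S)-1-methyl-3,3-diphenyltetrahydro-1H,3H-pyrrolo[1,2-c][1,3,2]oxazaborole] (20 mol%), catecholborane (1.8 equiv), toluene, −78 → −40 °C; aq. NaOH work-up, Et3N-treated silica
Reagents that add atoms: none
Why: Corey–Bakshi–Shibata reduction of a methyl alkenyl ketone, in which the alkenyl group acts as the large and methyl as the small substituent, should give the R carbinol with the S catalyst as for aryl methyl ketones, and catecholborane at low temperature spares the enol ether from hydroboration.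

Step 4
Reactants: 6 vanillin (4-hydroxy-3-methoxybenzaldehyde)
Product: 7 3-methoxy-4-(triisopropylsilyloxy)benzaldehyde
Conditions: TIPSCl (1.1 equiv), imidazole (2 equiv), DMF, rt
Reagents that add atoms: triisopropylsilyl chloride, CC(C)[Si](Cl)(C(C)C)C(C)C
Why: Imidazole-promoted silylation of the phenol installs a hindered silyl ether that should survive NaH, n-BuLi at −78 °C and ozone and is removed by fluoride without acid.

Step 5
Reactants: 7 3-methoxy-4-(triisopropylsilyloxy)benzaldehyde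
Product: 8 [3-methoxy-4-(triisopropylsilyloxy)phenyl]methanol
Conditions: NaBH4, EtOH, 0 °C
Reagents that add atoms: none
Why: Borohydride reduction of an aryl aldehyde to the benzylic alcohol is fast at 0 °C and leaves the aryl silyl ether intact.

Step 6
Reactants: 8 [3-methoxy-4-(triisopropylsilyloxy)phenyl]methanol
Product: 9 [4-(bromomethyl)-2-methoxyphenoxy]triisopropylsilane
Conditions: CBr4 (1.2 equiv), PPh3 (1.2 equiv), CH2Cl2, 0 °C; filtered through a short silica plug and used at once
Reagents that add atoms: carbon tetrabromide, BrC(Br)(Br)Br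
Why: The Appel reaction converts the benzylic alcohol to the bromide under neutral conditions, which suits this electron-rich and labile benzylic halide.

Step 7
Reactants: 5 (R,E)-4-[2,6-dimethoxy-4-(2-methyl-1,3-dioxolan-2-yl)phenoxy]but-3-en-2-ol; 9 [4-(bromomethyl)-2-methoxyphenoxy]triisopropylsilane
Product: 11 3-methoxy-4-(triisopropylsilyloxy)benzyl (R,E)-4-[2,6-dimethoxy-4-(2-methyl-1,3-dioxolan-2-yl)phenoxy]but-3-en-2-yl ether, via sodium alkoxide 10 (not isolated)
Conditions: NaH (1.2 equiv), THF/DMF (4:1), 0 °C; then 9 (1.2 equiv), Bu4NI (10 mol%), 0 °C → rt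
Reagents that add atoms: none
Why: Williamson etherification of the secondary alkoxide with a reactive benzylic bromide forms only an O–C bond, so the R carbinol centre and the E enol ether are carried over unchanged.

Step 8
Reactants: 11 3-methoxy-4-(triisopropylsilyloxy)benzyl (R,E)-4-[2,6-dimethoxy-4-(2-methyl-1,3-dioxolan-2-yl)phenoxy]but-3-en-2-yl ether
Product: 14 (1R,2S,E)-2-[2,6-dimethoxy-4-(2-methyl-1,3-dioxolan-2-yl)phenoxy]-1-[3-methoxy-4-(triisopropylsilyloxy)phenyl]pent-3-en-1-ol, via benzylic lithio ether 12 (not isolated), via lithium alkoxide 13 (not isolated)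
Conditions: n-BuLi (1.5 equiv), THF, −78 °C, 2 h; then sat. aq. NH4Cl, −78 °C → rt
Reagents that add atoms: none
Why: n-BuLi removes a proton from the ArCH2–O carbon, the only C–H flanked by both an aryl ring and oxygen, and the α-oxy benzyllithium 12 undergoes a concerted suprafacial [2,3]-sigmatropic shift through a five-membered envelope transition state in which the carbanion bonds to the aryloxy-bearing alkene terminus as the allylic C–O bond breaks; no ring is closed. The closest known reaction is the [2,3]-Wittig rearrangement of benzyl ethers of secondary E-allylic alcohols, which proceeds with 1,3-chirality transfer. C8 (C2 of 14) is controlled by the R carbinol centre: with its methyl group pseudo-equatorial the new bond forms on the alkene face from which the ether oxygen leaves, which should give 2S together with the E-propenyl group. C7 (C1 of 14) is controlled by the E geometry of the enol ether: ring A prefers the exo position of the envelope, away from the aryloxy substituent, which places C7–O and C8–OAr anti (erythro) and should give 1R. The step needs the [2,3] over the [1,2] pathway and benzylic over allylic, vinylic or ring lithiation; the low temperature, the tertiary nature of the competing allylic C–H and the slow ring metalation by n-BuLi in THF without an amine additive favour this. Selectivity with an aryl-stabilised carbanion may be moderate, so any threo isomer is to be separated by chromatography of 14.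

Step 9
Reactants: 14 (1R,2S,E)-2-[2,6-dimethoxy-4-(2-methyl-1,3-dioxolan-2-yl)phenoxy]-1-[3-methoxy-4-(triisopropylsilyloxy)phenyl]pent-3-en-1-ol
Product: 16 (1R,2S)-2-[2,6-dimethoxy-4-(2-methyl-1,3-dioxolan-2-yl)phenoxy]-1-[3-methoxy-4-(triisopropylsilyloxy)phenyl]propane-1,3-diol, via aldehyde 15 (not isolated)
Conditions: O3, CH2Cl2/MeOH (3:1), NaHCO3, Sudan Red 7B as end-point indicator, −78 °C; then NaBH4 (excess), −78 → 0 °C
Reagents that add atoms: ozone, [O-][O+]=O
Why: Ozonolysis of the disubstituted alkene, stopped at the indicator end point so the aryl rings are not attacked, followed by borohydride reduction of the peroxidic products in the same flask, should give the primary alcohol without letting the epimerisable α-aryloxy-β-hydroxy aldehyde accumulate, so both stereocentres are retained.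

Step 10
Reactants: 16 (1R,2S)-2-[2,6-dimethoxy-4-(2-methyl-1,3-dioxolan-2-yl)phenoxy]-1-[3-methoxy-4-(triisopropylsilyloxy)phenyl]propane-1,3-diol
Product: 17 1-[4-({(1R,2S)-1,3-dihydroxy-1-[3-methoxy-4-(triisopropylsilyloxy)phenyl]propan-2-yl}oxy)-3,5-dimethoxyphenyl]ethan-1-one
Conditions: pyridinium p-toluenesulfonate (10 mol%), acetone/H2O (10:1), rt
Reagents that add atoms: water, O
Why: Mild acid-catalysed hydrolysis of the electron-rich aryl methyl ketal is fast, and these conditions are too weak to ionise the benzylic C7 carbinol or to cleave the aryl silyl ether.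

Step 11
Reactants: 17 1-[4-({(1R,2S)-1,3-dihydroxy-1-[3-methoxy-4-(triisopropylsilyloxy)phenyl]propan-2-yl}oxy)-3,5-dimethoxyphenyl]ethan-1-one
Product: 18 1-(4-{[(1R,2S)-1,3-dihydroxy-1-(4-hydroxy-3-methoxyphenyl)propan-2-yl]oxy}-3,5-dimethoxyphenyl)ethan-1-one (CNP0242981.1)
Conditions: Bu4NF (1.1 equiv), AcOH (1.1 equiv), THF, 0 °C
Reagents that add atoms: none
Why: Fluoride cleaves the aryl silyl ether rapidly, and buffering with acetic acid keeps the liberated phenol protonated so that no quinone methide can form at C7.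

**Compound list**

1 | acetosyringone, 1-(4-hydroxy-3,5-dimethoxyphenyl)ethan-1-one | CC(=O)c1cc(OC)c(O)c(OC)c1 | starting material
2 | 2,6-dimethoxy-4-(2-methyl-1,3-dioxolan-2-yl)phenol | COc1cc(C2(C)OCCO2)cc(OC)c1O | intermediate
3 | but-3-yn-2-one | CC(=O)C#C | starting material
4 | (E)-4-[2,6-dimethoxy-4-(2-methyl-1,3-dioxolan-2-yl)phenoxy]but-3-en-2-one | CC(=O)/C=C/Oc1c(OC)cc(C2(C)OCCO2)cc1OC | intermediate
5 | (R,E)-4-[2,6-dimethoxy-4-(2-methyl-1,3-dioxolan-2-yl)phenoxy]but-3-en-2-ol | O[C@H](C)/C=C/Oc1c(OC)cc(C2(C)OCCO2)cc1OC | intermediate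
6 | vanillin, 4-hydroxy-3-methoxybenzaldehyde | COc1cc(C=O)ccc1O | starting material
7 | 3-methoxy-4-(triisopropylsilyloxy)benzaldehyde | COc1cc(C=O)ccc1O[Si](C(C)C)(C(C)C)C(C)C | intermediate
8 | [3-methoxy-4-(triisopropylsilyloxy)phenyl]methanol | COc1cc(CO)ccc1O[Si](C(C)C)(C(C)C)C(C)C | intermediate
9 | [4-(bromomethyl)-2-methoxyphenoxy]triisopropylsilane | COc1cc(CBr)ccc1O[Si](C(C)C)(C(C)C)C(C)C | intermediate
10 | sodium (R,E)-4-[2,6-dimethoxy-4-(2-methyl-1,3-dioxolan-2-yl)phenoxy]but-3-en-2-olate | [Na+].[O-][C@H](C)/C=C/Oc1c(OC)cc(C2(C)OCCO2)cc1OC | intermediate (not isolated)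
11 | 3-methoxy-4-(triisopropylsilyloxy)benzyl (R,E)-4-[2,6-dimethoxy-4-(2-methyl-1,3-dioxolan-2-yl)phenoxy]but-3-en-2-yl ether | COc1cc(CO[C@H](C)/C=C/Oc2c(OC)cc(C3(C)OCCO3)cc2OC)ccc1O[Si](C(C)C)(C(C)C)C(C)C | intermediate
12 | benzylic α-lithio derivative of ether 11 (lithiated carbon configurationally labile) | COc1cc(C([Li])O[C@H](C)/C=C/Oc2c(OC)cc(C3(C)OCCO3)cc2OC)ccc1O[Si](C(C)C)(C(C)C)C(C)C | intermediate (not isolated)
13 | lithium (1R,2S,E)-2-[2,6-dimethoxy-4-(2-methyl-1,3-dioxolan-2-yl)phenoxy]-1-[3-methoxy-4-(triisopropylsilyloxy)phenyl]pent-3-en-1-olate | [Li+].COc1cc([C@@H]([O-])[C@H](/C=C/C)Oc2c(OC)cc(C3(C)OCCO3)cc2OC)ccc1O[Si](C(C)C)(C(C)C)C(C)C | intermediate (not isolated)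
14 | (1R,2S,E)-2-[2,6-dimethoxy-4-(2-methyl-1,3-dioxolan-2-yl)phenoxy]-1-[3-methoxy-4-(triisopropylsilyloxy)phenyl]pent-3-en-1-ol | COc1cc([C@@H](O)[C@H](/C=C/C)Oc2c(OC)cc(C3(C)OCCO3)cc2OC)ccc1O[Si](C(C)C)(C(C)C)C(C)C | intermediate
15 | (2R,3R)-2-[2,6-dimethoxy-4-(2-methyl-1,3-dioxolan-2-yl)phenoxy]-3-hydroxy-3-[3-methoxy-4-(triisopropylsilyloxy)phenyl]propanal | COc1cc([C@@H](O)[C@H](C=O)Oc2c(OC)cc(C3(C)OCCO3)cc2OC)ccc1O[Si](C(C)C)(C(C)C)C(C)C | intermediate (not isolated)
16 | (1R,2S)-2-[2,6-dimethoxy-4-(2-methyl-1,3-dioxolan-2-yl)phenoxy]-1-[3-methoxy-4-(triisopropylsilyloxy)phenyl]propane-1,3-diol | COc1cc([C@@H](O)[C@H](CO)Oc2c(OC)cc(C3(C)OCCO3)cc2OC)ccc1O[Si](C(C)C)(C(C)C)C(C)C | intermediate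
17 | 1-[4-({(1R,2S)-1,3-dihydroxy-1-[3-methoxy-4-(triisopropylsilyloxy)phenyl]propan-2-yl}oxy)-3,5-dimethoxyphenyl]ethan-1-one | COc1cc([C@@H](O)[C@H](CO)Oc2c(OC)cc(C(C)=O)cc2OC)ccc1O[Si](C(C)C)(C(C)C)C(C)C | intermediate
18 | 1-(4-{[(1R,2S)-1,3-dihydroxy-1-(4-hydroxy-3-methoxyphenyl)propan-2-yl]oxy}-3,5-dimethoxyphenyl)ethan-1-one | COc1cc([C@@H](O)[C@H](CO)Oc2c(OC)cc(C(C)=O)cc2OC)ccc1O | target

**Step count and risks**

Total steps: 11. Longest linear sequence: 8 steps (steps 1, 2, 3, 7, 8, 9, 10, 11 from acetosyringone; equally steps 4–11 from vanillin).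

Steps most likely to fail:

1. Step 8. The carbanion may undergo the [1,2]-shift instead, lithiation may occur at the enol ether or on ring A, or the erythro preference may be eroded because an aryl-stabilised carbanion and an aryloxy-substituted terminus are a little-tested combination. Fallback: the C7–C8 bond is made by an auxiliary-controlled aldol addition followed by inversion at C7, setting out from phenol 2 and aldehyde 7 and returning at diol 16.
   - Phenol 2 is alkylated with purchased (R)-4-benzyl-3-(chloroacetyl)oxazolidin-2-one (K2CO3, NaI cat., acetone) to give (R)-4-benzyl-3-{[2,6-dimethoxy-4-(2-methyl-1,3-dioxolan-2-yl)phenoxy]acetyl}oxazolidin-2-one F1.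
   - Its dibutylboron Z-enolate (Bu2BOTf, i-Pr2NEt, CH2Cl2, −78 °C) adds to 7 to give the syn aldol adduct (R)-4-benzyl-3-{(2R,3S)-2-[2,6-dimethoxy-4-(2-methyl-1,3-dioxolan-2-yl)phenoxy]-3-hydroxy-3-[3-methoxy-4-(triisopropylsilyloxy)phenyl]propanoyl}oxazolidin-2-one F2.
   - LiBH4 (THF/MeOH, 0 °C) removes the auxiliary and gives the threo diol (1S,2S)-2-[2,6-dimethoxy-4-(2-methyl-1,3-dioxolan-2-yl)phenoxy]-1-[3-methoxy-4-(triisopropylsilyloxy)phenyl]propane-1,3-diol F3.
   - Selective acetylation of the primary hydroxyl (AcCl, 2,4,6-collidine, CH2Cl2, −78 °C) gives (2S,3S)-2-[2,6-dimethoxy-4-(2-methyl-1,3-dioxolan-2-yl)phenoxy]-3-hydroxy-3-[3-methoxy-4-(triisopropylsilyloxy)phenyl]propyl acetate F4.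
   - A Mitsunobu reaction (4-nitrobenzoic acid, PPh3, DIAD, THF, 0 °C) inverts C7 to give (1R,2S)-3-acetoxy-2-[2,6-dimethoxy-4-(2-methyl-1,3-dioxolan-2-yl)phenoxy]-1-[3-methoxy-4-(triisopropylsilyloxy)phenyl]propyl 4-nitrobenzoate F5.
   - K2CO3 in MeOH at 0 °C removes both esters and returns 16.

2. Step 3. Enantioselectivity may be insufficient because the β-aryloxy enone is a vinylogous ester with a weakly differentiated carbonyl, or the enol ether may be reduced or hydroborated. Fallback: a kinetic resolution replaces the asymmetric reduction, setting out from enone 4 and returning at alcohol 5.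
   - Luche reduction (NaBH4, CeCl3·7H2O, MeOH, −40 °C) gives racemic (E)-4-[2,6-dimethoxy-4-(2-methyl-1,3-dioxolan-2-yl)phenoxy]but-3-en-2-ol F6.
   - Immobilised Candida antarctica lipase B (Novozym 435) with vinyl acetate in MTBE at rt should acetylate the R enantiomer to (R,E)-4-[2,6-dimethoxy-4-(2-methyl-1,3-dioxolan-2-yl)phenoxy]but-3-en-2-yl acetate F7.
   - The unreacted (S,E)-4-[2,6-dimethoxy-4-(2-methyl-1,3-dioxolan-2-yl)phenoxy]but-3-en-2-ol F8 is separated and can be oxidised back to 4 with MnO2.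
   - K2CO3 in MeOH converts F7 into 5.

3. Step 9. Ozone may over-oxidise the two electron-rich aryl rings, or the α-aryloxy-β-hydroxy aldehyde may undergo retro-aldol cleavage or epimerise at C8 before it is reduced. Fallback: dihydroxylation and glycol cleavage in two stages, setting out from 14 and returning at aldehyde 15, which is reduced to 16.
   - OsO4 (2 mol%) with N-methylmorpholine N-oxide in acetone/H2O gives (1R,2R)-2-[2,6-dimethoxy-4-(2-methyl-1,3-dioxolan-2-yl)phenoxy]-1-[3-methoxy-4-(triisopropylsilyloxy)phenyl]pentane-1,3,4-triol F9 as a mixture of the two syn-3,4-diol diastereomers.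
   - NaIO4 in pH 7 buffered THF/H2O at 0 °C cleaves only the 3,4-diol to aldehyde 15.
   - NaBH4 added to the same flask reduces 15 to 16.

**Further compounds**

F1 | step 8 | (R)-4-benzyl-3-{[2,6-dimethoxy-4-(2-methyl-1,3-dioxolan-2-yl)phenoxy]acetyl}oxazolidin-2-one | COc1cc(C2(C)OCCO2)cc(OC)c1OCC(=O)N1[C@H](Cc2ccccc2)COC1=O
F2 | step 8 | (R)-4-benzyl-3-{(2R,3S)-2-[2,6-dimethoxy-4-(2-methyl-1,3-dioxolan-2-yl)phenoxy]-3-hydroxy-3-[3-methoxy-4-(triisopropylsilyloxy)phenyl]propanoyl}oxazolidin-2-one | COc1cc([C@H](O)[C@H](C(=O)N2[C@H](Cc3ccccc3)COC2=O)Oc2c(OC)cc(C3(C)OCCO3)cc2OC)ccc1O[Si](C(C)C)(C(C)C)C(C)C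
F3 | step 8 | (1S,2S)-2-[2,6-dimethoxy-4-(2-methyl-1,3-dioxolan-2-yl)phenoxy]-1-[3-methoxy-4-(triisopropylsilyloxy)phenyl]propane-1,3-diol | COc1cc([C@H](O)[C@H](CO)Oc2c(OC)cc(C3(C)OCCO3)cc2OC)ccc1O[Si](C(C)C)(C(C)C)C(C)C
F4 | step 8 | (2S,3S)-2-[2,6-dimethoxy-4-(2-methyl-1,3-dioxolan-2-yl)phenoxy]-3-hydroxy-3-[3-methoxy-4-(triisopropylsilyloxy)phenyl]propyl acetate | COc1cc([C@H](O)[C@H](COC(C)=O)Oc2c(OC)cc(C3(C)OCCO3)cc2OC)ccc1O[Si](C(C)C)(C(C)C)C(C)C
F5 | step 8 | (1R,2S)-3-acetoxy-2-[2,6-dimethoxy-4-(2-methyl-1,3-dioxolan-2-yl)phenoxy]-1-[3-methoxy-4-(triisopropylsilyloxy)phenyl]propyl 4-nitrobenzoate | COc1cc([C@@H](OC(=O)c2ccc(cc2)[N+](=O)[O-])[C@H](COC(C)=O)Oc2c(OC)cc(C3(C)OCCO3)cc2OC)ccc1O[Si](C(C)C)(C(C)C)C(C)C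
F6 | step 3 | racemic (E)-4-[2,6-dimethoxy-4-(2-methyl-1,3-dioxolan-2-yl)phenoxy]but-3-en-2-ol | CC(O)/C=C/Oc1c(OC)cc(C2(C)OCCO2)cc1OC
F7 | step 3 | (R,E)-4-[2,6-dimethoxy-4-(2-methyl-1,3-dioxolan-2-yl)phenoxy]but-3-en-2-yl acetate | CC(=O)O[C@H](C)/C=C/Oc1c(OC)cc(C2(C)OCCO2)cc1OC
F8 | step 3 | (S,E)-4-[2,6-dimethoxy-4-(2-methyl-1,3-dioxolan-2-yl)phenoxy]but-3-en-2-ol | O[C@@H](C)/C=C/Oc1c(OC)cc(C2(C)OCCO2)cc1OC
F9 | step 9 | (1R,2R)-2-[2,6-dimethoxy-4-(2-methyl-1,3-dioxolan-2-yl)phenoxy]-1-[3-methoxy-4-(triisopropylsilyloxy)phenyl]pentane-1,3,4-triol (C3 and C4 as a mixture of the two syn-diol diastereomers) | COc1cc([C@@H](O)[C@H](C(O)C(C)O)Oc2c(OC)cc(C3(C)OCCO3)cc2OC)ccc1O[Si](C(C)C)(C(C)C)C(C)C
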